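**Plan**

1. The target is 1,5-di-O-caffeoyl-4-O-succinyl-(−)-quinic acid. Retrosynthesis first cuts the two caffeate C–O bonds (O1, then O5) and takes the C3 carbinol back to a ketone. This exposes the enabling feature: in the cyclohexane, C1 is a tertiary carbinol carrying the carboxyl group and is separated from the C3 carbonyl only by the methylene C2, so the ring bond C1–C2 is an aldol bond to an α-keto ester.
2. Cutting C1–C2 opens the only carbocycle to an open-chain 2,6-diketo ester (C3 methyl ketone, C1 α-keto ester, O4 succinate, O5 benzyl ether). Both carbonyls go back to C=CH2 groups, and the chain is cut at C3–C4 (isopropenyl Grignard) and at C5–C6 (indium allylation with a 2-(bromomethyl)acrylate).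
3. Forward: C6–C1–CO2tBu is joined to C5, then C2–C3 to C4; O4 is succinylated; one ozonolysis unveils both ketones; the aldol closes the six-membered ring. Reduction at C3, caffeoylation of O5 and then of O1 in separate steps, and one acidolysis finish the synthesis.
4. Stereochemistry: C5 from Felkin–Anh addition to L-glyceraldehyde acetonide (its own stereocentre is excised afterwards); C4 from chelation-controlled addition next to the O5 benzyl ether; C1 from the chair transition state of the aldol; C3 from a chelation-directed syn reduction.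

Key step: step 8

Remark: quinic acid numbering is used for all intermediates, open-chain ones included. O5 travels as a benzyl ether and the O5 caffeate is installed only after ring closure, because a cinnamate would not survive ozonolysis and would be a leaving group β to both ketones.

**Route**

Step 1
Reactants: 1 5,6-O-isopropylidene-L-gulono-1,4-lactone
Product: 2 (4S)-2,2-dimethyl-1,3-dioxolane-4-carbaldehyde
Conditions: NaIO4 (2 equiv), H2O, pH 5.5 (NaOH), 0 °C to rt
Reagents that add atoms: none
Why: Malaprade glycol cleavage: periodate cuts the C2–C3 diol of the lactone, the glyoxylate ester so formed hydrolyses and a second equivalent cleaves the resulting α-hydroxy aldehyde, leaving C4–C6 as the aldehyde with the former C5 stereocentre untouched (the S centre of 2).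

Step 2
Reactants: 2 (4S)-2,2-dimethyl-1,3-dioxolane-4-carbaldehyde; 3 tert-butyl 2-(bromomethyl)prop-2-enoate
Product: 4 tert-butyl (4R)-4-[(4S)-2,2-dimethyl-1,3-dioxolan-4-yl]-4-hydroxy-2-methylidenebutanoate
Conditions: indium powder (In), THF/H2O (1:1), rt
Reagents that add atoms: none
Why: Indium-mediated Barbier-type 2-(alkoxycarbonyl)allylation in water; the non-chelated Felkin–Anh mode of the α-dioxolanyl aldehyde should give the anti adduct as the major diastereomer (the syn isomer is removed by chromatography), setting the future C5 as R, and the tert-butyl ester keeps the γ-hydroxy ester from lactonising.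

Step 3
Reactants: 4 tert-butyl (4R)-4-[(4S)-2,2-dimethyl-1,3-dioxolan-4-yl]-4-hydroxy-2-methylidenebutanoate
Product: 5 tert-butyl (4R)-4-(benzyloxy)-4-[(4S)-2,2-dimethyl-1,3-dioxolan-4-yl]-2-methylidenebutanoate
Conditions: 2-benzyloxy-1-methylpyridinium triflate, MgO, PhCF3, 85 °C
Reagents that add atoms: 2-benzyloxy-1-methylpyridinium trifluoromethanesulfonate, C[n+]1ccccc1OCc1ccccc1.[O-]S(=O)(=O)C(F)(F)F
Why: Dudley benzylation: benzyl transfer from the pyridinium salt under neutral, MgO-buffered conditions etherifies the secondary alcohol without base (no oxa-Michael chemistry at the acrylate) and without acid (acetonide and tert-butyl ester survive); the benzyl ether chelates in step 5, resists ozone in step 7 and is a poor leaving group in step 8.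

Step 4
Reactants: 5 tert-butyl (4R)-4-(benzyloxy)-4-[(4S)-2,2-dimethyl-1,3-dioxolan-4-yl]-2-methylidenebutanoate
Product: 7 tert-butyl (4R)-4-(benzyloxy)-2-methylidene-5-oxopentanoate, via diol 6 (not isolated)
Conditions: H5IO6, EtOAc, rt
Reagents that add atoms: none
Why: Periodic acid hydrolyses the terminal isopropylidene acetal and cleaves the liberated 1,2-diol in the same flask (Malaprade cleavage), excising the stereocentre that served as control element in step 2; the α-benzyloxy aldehyde is used crude so that its α-centre (future C5) does not epimerise.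

Step 5
Reactants: 7 tert-butyl (4R)-4-(benzyloxy)-2-methylidene-5-oxopentanoate; 8 prop-1-en-2-ylmagnesium bromide
Product: 9 tert-butyl (4R,5R)-4-(benzyloxy)-5-hydroxy-6-methyl-2-methylidenehept-6-enoate
Conditions: MgBr2·OEt2, CH2Cl2, −78 °C; then 8 (THF), −78 °C; aq NH4Cl
Reagents that add atoms: none
Why: Cram-chelate-controlled Grignard addition: MgBr2 locks the aldehyde and benzyloxy oxygens in a five-membered chelate and the alkenyl nucleophile attacks its less hindered face, which should give the 4,5-syn (threo) allylic alcohol and so sets C4; at −78 °C the chelated aldehyde outcompetes the tert-butyl acrylate, and the minor anti epimer is separated by chromatography.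

Step 6
Reactants: 9 tert-butyl (4R,5R)-4-(benzyloxy)-5-hydroxy-6-methyl-2-methylidenehept-6-enoate; 10 4-tert-butoxy-4-oxobutanoic acid
Product: 11 1-tert-butyl 4-[(3R,4R)-4-(benzyloxy)-6-(tert-butoxycarbonyl)-2-methylhepta-1,6-dien-3-yl] butanedioate
Conditions: EDC·HCl, DMAP (cat.), CH2Cl2, 0 °C to rt
Reagents that add atoms: none
Why: Steglich esterification (carbodiimide activation, DMAP catalysis) acylates the only hydroxyl, the secondary allylic one, with retention at C4.

Step 7
Reactants: 11 1-tert-butyl 4-[(3R,4R)-4-(benzyloxy)-6-(tert-butoxycarbonyl)-2-methylhepta-1,6-dien-3-yl] butanedioate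
Product: 13 tert-butyl (4R,5S)-4-(benzyloxy)-5-[(4-tert-butoxy-4-oxobutanoyl)oxy]-2,6-dioxoheptanoate, via bis-ozonide 12 (not isolated)
Conditions: O3, CH2Cl2, −78 °C; then Me2S, −78 °C to rt
Reagents that add atoms: ozone, [O-][O+]=O
Why: Ozonolysis (Criegee mechanism) with reductive work-up cleaves both 1,1-disubstituted alkenes in one operation, turning the isopropenyl group into the C3 methyl ketone and the 2-methylene ester into the C1 α-keto ester; benzyl ether and esters are inert at −78 °C, no stereocentre is touched, and the diketone is used at once because its keto ester hydrates readily.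

Step 8
Reactants: 13 tert-butyl (4R,5S)-4-(benzyloxy)-5-[(4-tert-butoxy-4-oxobutanoyl)oxy]-2,6-dioxoheptanoate
Product: 14 tert-butyl (1R,4S,5R)-5-(benzyloxy)-4-[(4-tert-butoxy-4-oxobutanoyl)oxy]-1-hydroxy-3-oxocyclohexane-1-carboxylate
Conditions: Et3N (0.3 equiv), CH2Cl2 (0.02 M), 0 °C to rt
Reagents that add atoms: none
Why: Triethylamine reversibly forms the ammonium enolate (or enol) of the C3 methyl ketone at C2, which adds to the C1 ketone of the α-keto ester, the most electrophilic carbonyl present, forming the C1–C2 bond; this is an amine-mediated direct intramolecular aldol addition, the reaction type established for carbocyclisation of ether-protected sugar diketones and the laboratory counterpart of the dehydroquinate-synthase ring closure. The cyclohexane closes in the 6-(enolendo)-exo-trig mode, whereas enolisation at C4 or C6 could only lead to four-membered rings and is therefore unproductive and reversible. The new stereocentre C1 is controlled by a chair transition state with O4 and O5 equatorial and the ketone oxygen axial, bridged to the enol(ate) oxygen through the ammonium proton, so that the ester ends equatorial and the hydroxyl cis to O4; the same isomer is the thermodynamically favoured one and the aldol is reversible. The step needs C2 to react in preference to C4 and C6 and must avoid β-elimination: the ring-size argument secures the first, and the second is secured by O5 being a benzyl ether (poor leaving group), by the weak substoichiometric base, and by stopping before the ketol can dehydrate.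

Step 9
Reactants: 14 tert-butyl (1R,4S,5R)-5-(benzyloxy)-4-[(4-tert-butoxy-4-oxobutanoyl)oxy]-1-hydroxy-3-oxocyclohexane-1-carboxylate
Product: 16 tert-butyl (1S,3R,4R,5R)-5-(benzyloxy)-4-[(4-tert-butoxy-4-oxobutanoyl)oxy]-1,3-dihydroxycyclohexane-1-carboxylate, via boron chelate 15 (not isolated)
Conditions: Et2BOMe, THF/MeOH (4:1), −78 °C; NaBH4, −78 °C; AcOH; MeOH co-evaporation
Reagents that add atoms: none
Why: Narasaka–Prasad reduction: the diethylboron group bridges the axial 1-hydroxyl and the C3 carbonyl on the upper face and also blocks the axial trajectory, so borohydride enters from the equatorial side and should give the axial 3-alcohol cis to O1 (1,3-syn diol, 3R); at −78 °C the esters are not reduced and the boron-bound O3 cannot take over the neighbouring succinyl group.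

Step 10
Reactants: 16 tert-butyl (1S,3R,4R,5R)-5-(benzyloxy)-4-[(4-tert-butoxy-4-oxobutanoyl)oxy]-1,3-dihydroxycyclohexane-1-carboxylate
Product: 17 tert-butyl (1R,3R,4S,5R)-5-(benzyloxy)-4-[(4-tert-butoxy-4-oxobutanoyl)oxy]-1-hydroxy-3-[(triethylsilyl)oxy]cyclohexane-1-carboxylate
Conditions: Et3SiCl, imidazole, DMF, 0 °C
Reagents that add atoms: chlorotriethylsilane, CC[Si](Cl)(CC)CC
Why: Silyl ether formation with steric discrimination: the secondary 3-hydroxyl is silylated while the tertiary 1-hydroxyl is not, and imidazole at 0 °C should not trigger 4→3 acyl migration.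

Step 11
Reactants: 17 tert-butyl (1R,3R,4S,5R)-5-(benzyloxy)-4-[(4-tert-butoxy-4-oxobutanoyl)oxy]-1-hydroxy-3-[(triethylsilyl)oxy]cyclohexane-1-carboxylate
Product: 18 tert-butyl (1R,3R,4S,5R)-4-[(4-tert-butoxy-4-oxobutanoyl)oxy]-1,5-dihydroxy-3-[(triethylsilyl)oxy]cyclohexane-1-carboxylate
Conditions: H2 (1 atm), Pd(OH)2/C, EtOAc, rt
Reagents that add atoms: none
Why: Hydrogenolysis of the benzyl ether under neutral conditions frees the 5-hydroxyl; no alkene is present at this stage, and silyl ether and esters survive in ethyl acetate.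

Step 12
Reactants: 19 3,4-dihydroxybenzaldehyde
Product: 20 2,2-dimethyl-1,3-benzodioxole-5-carbaldehyde
Conditions: Me2C(OMe)2, TsOH (cat.), toluene, reflux (MeOH removed)
Reagents that add atoms: 2,2-dimethoxypropane, COC(C)(C)OC
Why: Acid-catalysed ketal exchange of the catechol with 2,2-dimethoxypropane, driven by removal of methanol, gives the acetonide that is removed again in the final acidolysis.

Step 13
Reactants: 20 2,2-dimethyl-1,3-benzodioxole-5-carbaldehyde; 21 malonic acid
Product: 23 (2E)-3-(2,2-dimethyl-1,3-benzodioxol-5-yl)prop-2-enoic acid, via arylidenemalonic acid 22 (not isolated)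
Conditions: pyridine, piperidine (cat.), 90 °C
Reagents that add atoms: none
Why: Knoevenagel–Doebner condensation: the arylidenemalonic acid decarboxylates in hot pyridine to the (E)-cinnamic acid, and the base-stable acetonide is unaffected.

Step 14
Reactants: 23 (2E)-3-(2,2-dimethyl-1,3-benzodioxol-5-yl)prop-2-enoic acid
Product: 24 (2E)-3-(2,2-dimethyl-1,3-benzodioxol-5-yl)prop-2-enoyl chloride
Conditions: (COCl)2, DMF (cat.), CH2Cl2, 0 °C to rt; volatiles removed, used crude
Reagents that add atoms: oxalyl chloride, ClC(=O)C(=O)Cl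
Why: Acid chloride formation through the chloroiminium (Vilsmeier-type) species generated from oxalyl chloride and catalytic DMF; the anhydrous conditions leave the catechol acetonide and the (E)-alkene intact, and the chloride is prepared fresh for each of the two acylations that follow.

Step 15
Reactants: 18 tert-butyl (1R,3R,4S,5R)-4-[(4-tert-butoxy-4-oxobutanoyl)oxy]-1,5-dihydroxy-3-[(triethylsilyl)oxy]cyclohexane-1-carboxylate; 24 (2E)-3-(2,2-dimethyl-1,3-benzodioxol-5-yl)prop-2-enoyl chloride
Product: 25 tert-butyl (1R,3R,4S,5R)-4-[(4-tert-butoxy-4-oxobutanoyl)oxy]-5-{[(2E)-3-(2,2-dimethyl-1,3-benzodioxol-5-yl)prop-2-enoyl]oxy}-1-hydroxy-3-[(triethylsilyl)oxy]cyclohexane-1-carboxylate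
Conditions: 24 (1.1 equiv), pyridine, DMAP (cat.), CH2Cl2, 0 °C
Reagents that add atoms: none
Why: DMAP-catalysed acylation (nucleophilic catalysis through the acylpyridinium ion) with a slight excess of 24 at 0 °C esterifies the equatorial secondary 5-hydroxyl, while the hindered tertiary 1-hydroxyl should not react under these conditions and the short reaction time at low temperature should prevent 4→5 succinyl migration.

Step 16
Reactants: 25 tert-butyl (1R,3R,4S,5R)-4-[(4-tert-butoxy-4-oxobutanoyl)oxy]-5-{[(2E)-3-(2,2-dimethyl-1,3-benzodioxol-5-yl)prop-2-enoyl]oxy}-1-hydroxy-3-[(triethylsilyl)oxy]cyclohexane-1-carboxylate; 24 (2E)-3-(2,2-dimethyl-1,3-benzodioxol-5-yl)prop-2-enoyl chloride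
Product: 26 tert-butyl (1R,3R,4S,5R)-4-[(4-tert-butoxy-4-oxobutanoyl)oxy]-1,5-bis{[(2E)-3-(2,2-dimethyl-1,3-benzodioxol-5-yl)prop-2-enoyl]oxy}-3-[(triethylsilyl)oxy]cyclohexane-1-carboxylate
Conditions: 24 (3 equiv), DMAP (2 equiv), pyridine, ClCH2CH2Cl, 50 °C
Reagents that add atoms: none
Why: Forcing DMAP-mediated acylation of a tertiary alcohol by a cinnamoyl chloride that cannot form a ketene, the method used for 1-O-cinnamoyl quinic acid derivatives; the substrate has no ketone and no other free hydroxyl, so excess reagent and warming should cause neither elimination nor acyl migration.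

Step 17
Reactants: 26 tert-butyl (1R,3R,4S,5R)-4-[(4-tert-butoxy-4-oxobutanoyl)oxy]-1,5-bis{[(2E)-3-(2,2-dimethyl-1,3-benzodioxol-5-yl)prop-2-enoyl]oxy}-3-[(triethylsilyl)oxy]cyclohexane-1-carboxylate
Product: 27 (1S,3R,4R,5R)-4-[(3-carboxypropanoyl)oxy]-1,5-bis{[(2E)-3-(3,4-dihydroxyphenyl)prop-2-enoyl]oxy}-3-hydroxycyclohexane-1-carboxylic acid
Conditions: TFA/CH2Cl2/H2O (10:10:1), 0 °C to rt
Reagents that add atoms: none
Why: Global acidolysis: aqueous trifluoroacetic acid cleaves both tert-butyl esters (tert-butyl cation mechanism), both catechol acetonides and the triethylsilyl ether, while the caffeoyl and succinyl esters are acid-stable, the tertiary C1–O bond cannot ionise next to the carboxyl group and acyl migration is slow at low pH.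

**Compound list**

1 | 5,6-O-isopropylidene-L-gulono-1,4-lactone | O=C1O[C@H]([C@@H]2COC(C)(C)O2)[C@H](O)[C@@H]1O | starting material
2 | (4S)-2,2-dimethyl-1,3-dioxolane-4-carbaldehyde (L-glyceraldehyde acetonide) | O=C[C@@H]1COC(C)(C)O1 | intermediate
3 | tert-butyl 2-(bromomethyl)prop-2-enoate | C=C(CBr)C(=O)OC(C)(C)C | starting material
4 | tert-butyl (4R)-4-[(4S)-2,2-dimethyl-1,3-dioxolan-4-yl]-4-hydroxy-2-methylidenebutanoate | C=C(C[C@@H](O)[C@@H]1COC(C)(C)O1)C(=O)OC(C)(C)C | intermediate
5 | tert-butyl (4R)-4-(benzyloxy)-4-[(4S)-2,2-dimethyl-1,3-dioxolan-4-yl]-2-methylidenebutanoate | C=C(C[C@@H](OCc1ccccc1)[C@@H]1COC(C)(C)O1)C(=O)OC(C)(C)C | intermediate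
6 | tert-butyl (4R,5S)-4-(benzyloxy)-5,6-dihydroxy-2-methylidenehexanoate | C=C(C[C@@H](OCc1ccccc1)[C@@H](O)CO)C(=O)OC(C)(C)C | intermediate (not isolated)
7 | tert-butyl (4R)-4-(benzyloxy)-2-methylidene-5-oxopentanoate | C=C(C[C@@H](OCc1ccccc1)C=O)C(=O)OC(C)(C)C | intermediate
8 | prop-1-en-2-ylmagnesium bromide | CC(=C)[Mg]Br | starting material
9 | tert-butyl (4R,5R)-4-(benzyloxy)-5-hydroxy-6-methyl-2-methylidenehept-6-enoate (4,5-syn) | C=C(C)[C@@H](O)[C@H](OCc1ccccc1)CC(=C)C(=O)OC(C)(C)C | intermediate
10 | 4-tert-butoxy-4-oxobutanoic acid (mono-tert-butyl succinate) | CC(C)(C)OC(=O)CCC(=O)O | starting material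
11 | 1-tert-butyl 4-[(3R,4R)-4-(benzyloxy)-6-(tert-butoxycarbonyl)-2-methylhepta-1,6-dien-3-yl] butanedioate | C=C(C)[C@@H](OC(=O)CCC(=O)OC(C)(C)C)[C@H](OCc1ccccc1)CC(=C)C(=O)OC(C)(C)C | intermediate
12 | bis-ozonide of 11: each C=CH2 replaced by a 1,2,4-trioxolane, C4 and C5 as in 11, mixture at the two trioxolane carbons | CC1(OCOO1)[C@@H](OC(=O)CCC(=O)OC(C)(C)C)[C@H](OCc1ccccc1)CC1(OCOO1)C(=O)OC(C)(C)C | intermediate (not isolated)
13 | tert-butyl (4R,5S)-4-(benzyloxy)-5-[(4-tert-butoxy-4-oxobutanoyl)oxy]-2,6-dioxoheptanoate | CC(=O)[C@@H](OC(=O)CCC(=O)OC(C)(C)C)[C@H](OCc1ccccc1)CC(=O)C(=O)OC(C)(C)C | intermediate (aldol precursor)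
14 | tert-butyl (1R,4S,5R)-5-(benzyloxy)-4-[(4-tert-butoxy-4-oxobutanoyl)oxy]-1-hydroxy-3-oxocyclohexane-1-carboxylate (tert-butyl 5-O-benzyl-4-O-succinyl-3-dehydroquinate, succinyl as tert-butyl ester) | CC(C)(C)OC(=O)CCC(=O)O[C@@H]1C(=O)C[C@@](O)(C(=O)OC(C)(C)C)C[C@H]1OCc1ccccc1 | intermediate (aldol product)
15 | 1-O-diethylboryl chelate of 14 | CC(C)(C)OC(=O)CCC(=O)O[C@@H]1C(=O)C[C@@](OB(CC)CC)(C(=O)OC(C)(C)C)C[C@H]1OCc1ccccc1 | intermediate (not isolated)
16 | tert-butyl (1S,3R,4R,5R)-5-(benzyloxy)-4-[(4-tert-butoxy-4-oxobutanoyl)oxy]-1,3-dihydroxycyclohexane-1-carboxylate | CC(C)(C)OC(=O)CCC(=O)O[C@@H]1[C@H](O)C[C@@](O)(C(=O)OC(C)(C)C)C[C@H]1OCc1ccccc1 | intermediate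
17 | tert-butyl (1R,3R,4S,5R)-5-(benzyloxy)-4-[(4-tert-butoxy-4-oxobutanoyl)oxy]-1-hydroxy-3-[(triethylsilyl)oxy]cyclohexane-1-carboxylate | CC(C)(C)OC(=O)CCC(=O)O[C@@H]1[C@H](O[Si](CC)(CC)CC)C[C@@](O)(C(=O)OC(C)(C)C)C[C@H]1OCc1ccccc1 | intermediate
18 | tert-butyl (1R,3R,4S,5R)-4-[(4-tert-butoxy-4-oxobutanoyl)oxy]-1,5-dihydroxy-3-[(triethylsilyl)oxy]cyclohexane-1-carboxylate | CC(C)(C)OC(=O)CCC(=O)O[C@@H]1[C@H](O[Si](CC)(CC)CC)C[C@@](O)(C(=O)OC(C)(C)C)C[C@H]1O | intermediate
19 | 3,4-dihydroxybenzaldehyde | O=Cc1ccc(O)c(O)c1 | starting material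
20 | 2,2-dimethyl-1,3-benzodioxole-5-carbaldehyde | O=Cc1ccc2OC(C)(C)Oc2c1 | intermediate
21 | malonic acid | OC(=O)CC(=O)O | starting material
22 | 2-[(2,2-dimethyl-1,3-benzodioxol-5-yl)methylidene]propanedioic acid | OC(=O)C(=Cc1ccc2OC(C)(C)Oc2c1)C(=O)O | intermediate (not isolated)
23 | (2E)-3-(2,2-dimethyl-1,3-benzodioxol-5-yl)prop-2-enoic acid | OC(=O)/C=C/c1ccc2OC(C)(C)Oc2c1 | intermediate
24 | (2E)-3-(2,2-dimethyl-1,3-benzodioxol-5-yl)prop-2-enoyl chloride | ClC(=O)/C=C/c1ccc2OC(C)(C)Oc2c1 | intermediate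
25 | tert-butyl (1R,3R,4S,5R)-4-[(4-tert-butoxy-4-oxobutanoyl)oxy]-5-{[(2E)-3-(2,2-dimethyl-1,3-benzodioxol-5-yl)prop-2-enoyl]oxy}-1-hydroxy-3-[(triethylsilyl)oxy]cyclohexane-1-carboxylate | CC(C)(C)OC(=O)CCC(=O)O[C@@H]1[C@H](O[Si](CC)(CC)CC)C[C@@](O)(C(=O)OC(C)(C)C)C[C@H]1OC(=O)/C=C/c1ccc2OC(C)(C)Oc2c1 | intermediate
26 | tert-butyl (1R,3R,4S,5R)-4-[(4-tert-butoxy-4-oxobutanoyl)oxy]-1,5-bis{[(2E)-3-(2,2-dimethyl-1,3-benzodioxol-5-yl)prop-2-enoyl]oxy}-3-[(triethylsilyl)oxy]cyclohexane-1-carboxylate | CC(C)(C)OC(=O)CCC(=O)O[C@@H]1[C@H](O[Si](CC)(CC)CC)C[C@@](OC(=O)/C=C/c2ccc3OC(C)(C)Oc3c2)(C(=O)OC(C)(C)C)C[C@H]1OC(=O)/C=C/c1ccc2OC(C)(C)Oc2c1 | intermediate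
27 | (1S,3R,4R,5R)-4-[(3-carboxypropanoyl)oxy]-1,5-bis{[(2E)-3-(3,4-dihydroxyphenyl)prop-2-enoyl]oxy}-3-hydroxycyclohexane-1-carboxylic acid (1,5-di-O-caffeoyl-4-O-succinylquinic acid) | O=C(O)CCC(=O)O[C@@H]1[C@H](O)C[C@@](OC(=O)/C=C/c2ccc(O)c(O)c2)(C(=O)O)C[C@H]1OC(=O)/C=C/c1ccc(O)c(O)c1 | target

**Step count and risks**

Total steps: 17. Longest linear sequence: 14 (steps 1–11, 15, 16, 17); steps 12–14 form the side branch to acid chloride 24.

Most likely to fail:

Step 8 (aldol ring closure). The methyl group is the least acidic of the three enolisable positions. C4, acidified by its acyloxy group, may enolise first and then epimerise or expel benzyl alcohol from C5, and addition through an open transition state would erode the ratio at C1. The fallback carries O4 as a silyl ether through the ring closure, so that the nucleophilic ketone matches the ether-protected sugar diketones for which this cyclisation is established. It sets out from 9: silylation (Et3SiCl, imidazole) gives tert-butyl (4R,5R)-4-(benzyloxy)-6-methyl-2-methylidene-5-[(triethylsilyl)oxy]hept-6-enoate F1. Ozonolysis as in step 7 gives tert-butyl (4R,5S)-4-(benzyloxy)-2,6-dioxo-5-[(triethylsilyl)oxy]heptanoate F2. The amine-mediated aldol, which can now be run longer or with L-proline, gives tert-butyl (1R,4S,5R)-5-(benzyloxy)-1-hydroxy-3-oxo-4-[(triethylsilyl)oxy]cyclohexane-1-carboxylate F3. HF·pyridine then frees tert-butyl (1R,4S,5R)-5-(benzyloxy)-1,4-dihydroxy-3-oxocyclohexane-1-carboxylate F4, whose only secondary hydroxyl is esterified with 10 (EDC, DMAP), which returns to the route at 14.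

Step 16 (caffeoylation of the tertiary 1-hydroxyl). Acylation may stall, because the axial tertiary 1-hydroxyl is shielded by the tert-butyl ester and the syn-axial silyloxy group. The fallback builds the 1-O-cinnamoyl unit by olefination. It sets out from 25: diethylphosphonoacetic acid and DCC acylate through the small, highly electrophilic phosphonoketene, which esterifies tertiary alcohols, and give tert-butyl (1R,3R,4S,5R)-4-[(4-tert-butoxy-4-oxobutanoyl)oxy]-1-{[(diethoxyphosphoryl)acetyl]oxy}-5-{[(2E)-3-(2,2-dimethyl-1,3-benzodioxol-5-yl)prop-2-enoyl]oxy}-3-[(triethylsilyl)oxy]cyclohexane-1-carboxylate F5. A Horner–Wadsworth–Emmons reaction with aldehyde 20 (LiCl, DBU, MeCN) then forms the (E)-alkene and returns to the route at 26.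

Step 5 (chelation-controlled Grignard addition). Incomplete chelation would let the Felkin–Anh mode compete and lower the syn selectivity at C4. The fallback uses the unwanted epimer and sets out from 7: the anti alcohol tert-butyl (4R,5S)-4-(benzyloxy)-5-hydroxy-6-methyl-2-methylidenehept-6-enoate F6 is separated and esterified with 10 under Mitsunobu conditions (PPh3, DIAD, THF), with inversion at C4. It returns to the route at 11, so both epimers converge.

**Further compounds**

F1 | step 8 | tert-butyl (4R,5R)-4-(benzyloxy)-6-methyl-2-methylidene-5-[(triethylsilyl)oxy]hept-6-enoate | C=C(C)[C@@H](O[Si](CC)(CC)CC)[C@H](OCc1ccccc1)CC(=C)C(=O)OC(C)(C)C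
F2 | step 8 | tert-butyl (4R,5S)-4-(benzyloxy)-2,6-dioxo-5-[(triethylsilyl)oxy]heptanoate | CC(=O)[C@@H](O[Si](CC)(CC)CC)[C@H](OCc1ccccc1)CC(=O)C(=O)OC(C)(C)C
F3 | step 8 | tert-butyl (1R,4S,5R)-5-(benzyloxy)-1-hydroxy-3-oxo-4-[(triethylsilyl)oxy]cyclohexane-1-carboxylate | CC[Si](CC)(CC)O[C@@H]1C(=O)C[C@@](O)(C(=O)OC(C)(C)C)C[C@H]1OCc1ccccc1
F4 | step 8 | tert-butyl (1R,4S,5R)-5-(benzyloxy)-1,4-dihydroxy-3-oxocyclohexane-1-carboxylate | O[C@@H]1C(=O)C[C@@](O)(C(=O)OC(C)(C)C)C[C@H]1OCc1ccccc1
F5 | step 16 | tert-butyl (1R,3R,4S,5R)-4-[(4-tert-butoxy-4-oxobutanoyl)oxy]-1-{[(diethoxyphosphoryl)acetyl]oxy}-5-{[(2E)-3-(2,2-dimethyl-1,3-benzodioxol-5-yl)prop-2-enoyl]oxy}-3-[(triethylsilyl)oxy]cyclohexane-1-carboxylate | CC(C)(C)OC(=O)CCC(=O)O[C@@H]1[C@H](O[Si](CC)(CC)CC)C[C@@](OC(=O)CP(=O)(OCC)OCC)(C(=O)OC(C)(C)C)C[C@H]1OC(=O)/C=C/c1ccc2OC(C)(C)Oc2c1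
F6 | step 5 | tert-butyl (4R,5S)-4-(benzyloxy)-5-hydroxy-6-methyl-2-methylidenehept-6-enoate | C=C(C)[C@H](O)[C@H](OCc1ccccc1)CC(=C)C(=O)OC(C)(C)C
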